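Everything rests on cutting ring C at C4a–C4, C4–C3 and O1–C2. C4 is an isolated carbonyl carbon held only by C4a of ring A and by C3, so it can come from carbon monoxide. C3, C2 and ring B come from 4-(benzyloxy)phenylacetylene. Ring A comes from 2-iodo-5-methoxybenzene-1,3-diol, whose mirror plane through C4a and C7 makes both hydroxyls equivalent: one becomes O1, the other stays as the 5-hydroxyl. One palladium-catalysed carbonylative coupling–cyclisation therefore forms three bonds and ring C. The 3-methoxy group and the 4'-prenyl ether are then attached by conventional steps, a single hydrogenolysis freeing both phenols.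

Key step: step 2

Remark: the target, 5-hydroxy-3,7-dimethoxy-4'-(prenyloxy)flavone, has no stereocentre and no stereogenic double bond, so nothing stereochemical has to be set. Dimethyldioxirane (DMDO), used only in a fallback, is assumed to be a freshly prepared acetone solution.

Step 1
Reactants: 1 5-methoxyresorcinol (5-methoxybenzene-1,3-diol)
Product: 2 2-iodo-5-methoxybenzene-1,3-diol
Conditions: I2 (1.0 equiv), NaHCO3 (1.1 equiv), THF/H2O 1:1, 0 °C
Reagents that add atoms: iodine, II
Why: Electrophilic aromatic iodination under bicarbonate should go to C2, the carbon ortho to both hydroxyls and para to the methoxy group, as the same protocol does with resorcinol, while one equivalent of iodine at 0 °C limits attack at C4/C6 and di-iodination.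

Step 2
Reactants: 2 2-iodo-5-methoxybenzene-1,3-diol, 3 1-(benzyloxy)-4-ethynylbenzene (1.3 equiv), 4 carbon monoxide
Product: 7 2-[4-(benzyloxy)phenyl]-5-hydroxy-7-methoxy-4H-chromen-4-one, via aryl ynone 5 (not isolated), via diethylamino enaminone 6 (not isolated)
Conditions: PdCl2(dppf) (5 mol %), CO (20 bar), degassed Et2NH, 100 °C, no copper salt
Reagents that add atoms: none
Why: Zerovalent palladium, generated from PdCl2(dppf) in the amine, inserts into the C–I bond at the future C4a, CO insertion gives an aroylpalladium species, and amine-assisted alkynylation with reductive elimination delivers ynone 5 (bonds C4a–C4 and C4–C3). Diethylamine then adds in conjugate fashion to give enaminone 6, and a phenolic oxygen attacks the amine-bearing carbon and expels diethylamine, a 6-endo-trig addition–elimination that forms O1–C2 and closes ring C. The closest known reaction type is the palladium-catalysed carbonylative Sonogashira annulation of o-iodophenols with terminal alkynes to flavones. No stereocentre is formed. The step needs carbonylative over direct coupling, which CO pressure and the absence of copper should secure, and six- over five-membered closure, which the enaminone secures because the oxygen can then only displace the amine at the future C2. No choice between the two hydroxyls arises, because the mirror plane of 2 makes them equivalent, and the one left over is the 5-hydroxyl of 7.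

Step 3
Reactants: 7 2-[4-(benzyloxy)phenyl]-5-hydroxy-7-methoxy-4H-chromen-4-one
Product: 8 5-(benzyloxy)-2-[4-(benzyloxy)phenyl]-7-methoxy-4H-chromen-4-one
Conditions: BnBr (1.5 equiv), K2CO3, DMF, 70 °C
Reagents that add atoms: benzyl bromide, BrCc1ccccc1
Why: Williamson etherification of the only hydroxyl, which is hydrogen-bonded to C4=O and therefore needs DMF and heat, masks the acidic proton that would otherwise consume base and deactivate C3 in the next step.

Step 4
Reactants: 8 5-(benzyloxy)-2-[4-(benzyloxy)phenyl]-7-methoxy-4H-chromen-4-one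
Product: 11 5-(benzyloxy)-2-[4-(benzyloxy)phenyl]-3-hydroxy-7-methoxy-4H-chromen-4-one, via 3-lithiochromone 9 (not isolated), via dimethyl boronate 10 (not isolated)
Conditions: LDA (1.5 equiv), THF, −78 °C; B(OMe)3, −78 °C → rt; AcOH, 30% H2O2, 0 °C → rt
Reagents that add atoms: hydrogen peroxide, OO
Why: LDA should remove the vinylic C3–H next to the carbonyl (the known C3 lithiation of alkoxyflavones), trimethyl borate traps the anion as boronate 10, and peroxide oxidation of the C–B bond by 1,2-migration gives the flavonol, the benzyl and methyl ethers being inert to all three reagents at these temperatures.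

Step 5
Reactants: 11 5-(benzyloxy)-2-[4-(benzyloxy)phenyl]-3-hydroxy-7-methoxy-4H-chromen-4-one
Product: 12 5-(benzyloxy)-2-[4-(benzyloxy)phenyl]-3,7-dimethoxy-4H-chromen-4-one
Conditions: MeI (2 equiv), K2CO3, acetone, reflux
Reagents that add atoms: iodomethane, CI
Why: Williamson O-methylation of the acidic enolic 3-hydroxyl, the only free hydroxyl in 11, should be clean.

Step 6
Reactants: 12 5-(benzyloxy)-2-[4-(benzyloxy)phenyl]-3,7-dimethoxy-4H-chromen-4-one
Product: 13 5-hydroxy-2-(4-hydroxyphenyl)-3,7-dimethoxy-4H-chromen-4-one
Conditions: H2 (1 atm), 10% Pd/C, THF/MeOH, rt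
Reagents that add atoms: none
Why: Catalytic hydrogenolysis should cleave both benzyl ethers at once, while the tetrasubstituted C2=C3 bond of the chromone (a vinylogous ester) and the methyl ethers are not reduced at 1 atm and room temperature.

Step 7
Reactants: 13 5-hydroxy-2-(4-hydroxyphenyl)-3,7-dimethoxy-4H-chromen-4-one, 14 prenyl bromide (1-bromo-3-methylbut-2-ene, 1.1 equiv)
Product: 15 5-hydroxy-3,7-dimethoxy-2-{4-[(3-methylbut-2-en-1-yl)oxy]phenyl}-4H-chromen-4-one
Conditions: K2CO3 (1.2 equiv), acetone, rt
Reagents that add atoms: none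
Why: Williamson alkylation (SN2 at the primary allylic carbon) should occur only at the 4'-hydroxyl, the more acidic and unhindered phenol, because the 5-hydroxyl is held in a hydrogen bond to C4=O and is far less nucleophilic under mild carbonate conditions.

Compound list
1 | 5-methoxyresorcinol (5-methoxybenzene-1,3-diol) | COc1cc(O)cc(O)c1 | starting material
2 | 2-iodo-5-methoxybenzene-1,3-diol | COc1cc(O)c(I)c(O)c1 | intermediate
3 | 1-(benzyloxy)-4-ethynylbenzene | C#Cc1ccc(OCc2ccccc2)cc1 | starting material
4 | carbon monoxide | [C-]#[O+] | starting material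
5 | aryl ynone 3-[4-(benzyloxy)phenyl]-1-(2,6-dihydroxy-4-methoxyphenyl)prop-2-yn-1-one, formed in the flask and not isolated | COc1cc(O)c(C(=O)C#Cc2ccc(OCc3ccccc3)cc2)c(O)c1 | intermediate
6 | diethylamino enaminone (E)-3-[4-(benzyloxy)phenyl]-3-(diethylamino)-1-(2,6-dihydroxy-4-methoxyphenyl)prop-2-en-1-one, formed in the flask and not isolated; its geometry is lost on ring closure | CCN(CC)/C(c1ccc(OCc2ccccc2)cc1)=C/C(=O)c1c(O)cc(OC)cc1O | intermediate
7 | 2-[4-(benzyloxy)phenyl]-5-hydroxy-7-methoxy-4H-chromen-4-one | COc1cc(O)c2c(=O)cc(-c3ccc(OCc4ccccc4)cc3)oc2c1 | intermediate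
8 | 5-(benzyloxy)-2-[4-(benzyloxy)phenyl]-7-methoxy-4H-chromen-4-one | COc1cc(OCc2ccccc2)c2c(=O)cc(-c3ccc(OCc4ccccc4)cc3)oc2c1 | intermediate
9 | 3-lithiochromone, the 3-lithio derivative of 8, formed in the flask and not isolated | COc1cc(OCc2ccccc2)c2c(=O)c([Li])c(-c3ccc(OCc4ccccc4)cc3)oc2c1 | intermediate
10 | dimethyl {5-(benzyloxy)-2-[4-(benzyloxy)phenyl]-7-methoxy-4-oxo-4H-chromen-3-yl}boronate, formed in the flask and not isolated | COc1cc(OCc2ccccc2)c2c(=O)c(B(OC)OC)c(-c3ccc(OCc4ccccc4)cc3)oc2c1 | intermediate
11 | 5-(benzyloxy)-2-[4-(benzyloxy)phenyl]-3-hydroxy-7-methoxy-4H-chromen-4-one | COc1cc(OCc2ccccc2)c2c(=O)c(O)c(-c3ccc(OCc4ccccc4)cc3)oc2c1 | intermediate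
12 | 5-(benzyloxy)-2-[4-(benzyloxy)phenyl]-3,7-dimethoxy-4H-chromen-4-one | COc1cc(OCc2ccccc2)c2c(=O)c(OC)c(-c3ccc(OCc4ccccc4)cc3)oc2c1 | intermediate
13 | 5-hydroxy-2-(4-hydroxyphenyl)-3,7-dimethoxy-4H-chromen-4-one | COc1cc(O)c2c(=O)c(OC)c(-c3ccc(O)cc3)oc2c1 | intermediate
14 | prenyl bromide (1-bromo-3-methylbut-2-ene) | CC(C)=CCBr | starting material
15 | 5-hydroxy-3,7-dimethoxy-2-{4-[(3-methylbut-2-en-1-yl)oxy]phenyl}-4H-chromen-4-one | COc1cc(O)c2c(=O)c(OC)c(-c3ccc(OCC=C(C)C)cc3)oc2c1 | target

Total step count: 7. Longest linear sequence: 7 steps (1 → 2 → 7 → 8 → 11 → 12 → 13 → 15).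

Steps most likely to fail

1. Step 2 (key step). Oxidative addition into the electron-rich C–I bond flanked by two hydroxyls may be slow. Reductive loss of iodine, capture of the aroylpalladium intermediate by diethylamine to give an amide, or CO-free coupling followed by five-membered closure could then take over. The fallback sets out from 1 and 3 and comes back to the route at 7; it brings in C4 as a formyl carbon by organolithium chemistry instead of CO. Compound 1 is protected with MOMCl and i-Pr2NEt in CH2Cl2 as 1-methoxy-3,5-bis(methoxymethoxy)benzene F1. n-BuLi in THF at 0 °C should lithiate the carbon between the two acetal oxygens, and DMF then gives 4-methoxy-2,6-bis(methoxymethoxy)benzaldehyde F2. The lithium acetylide of 3 (n-BuLi, THF, −78 °C) adds to the aldehyde to give racemic 3-[4-(benzyloxy)phenyl]-1-[4-methoxy-2,6-bis(methoxymethoxy)phenyl]prop-2-yn-1-ol F3. MnO2 in CH2Cl2 oxidises this to 3-[4-(benzyloxy)phenyl]-1-[4-methoxy-2,6-bis(methoxymethoxy)phenyl]prop-2-yn-1-one F4. HCl in MeOH at rt removes both acetals to give ynone 5, and warming with Et2NH in EtOH closes it through enaminone 6 to 7.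

2. Step 1. Site selectivity may be poor, with iodine entering between a hydroxyl and the methoxy group, and a second iodination or loss of iodine from the product in light or acid may occur. The fallback sets out from 1 and comes back at 2; it fixes the site by directed ortho-metalation instead of electrophilic substitution. Compound 1 is converted with MOMCl and i-Pr2NEt into 1-methoxy-3,5-bis(methoxymethoxy)benzene F5 (identical in structure with F1). Lithiation between the two acetal groups with n-BuLi in THF at 0 °C and a quench with I2 should give 2-iodo-5-methoxy-1,3-bis(methoxymethoxy)benzene F6. Brief treatment with HCl in MeOH at rt releases 2.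

3. Step 4. Deprotonation at C3 may be incomplete or may compete with metalation at the benzylic CH2 groups or on ring A, and the C–B bond may be protonated before oxidation, which returns 8. The fallback sets out from 8 and comes back at 11; it uses electrophilic oxygen transfer instead of metalation. DMDO in acetone/CH2Cl2 at 0 °C should epoxidise C2=C3 to racemic 5-(benzyloxy)-2-[4-(benzyloxy)phenyl]-2,3-epoxy-7-methoxychroman-4-one F7 (ring fusion necessarily cis). Catalytic TsOH in CH2Cl2 should open the epoxide, and tautomerisation of the resulting enol gives 11.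

Further compounds
F1 | step 2 | 1-methoxy-3,5-bis(methoxymethoxy)benzene | COCOc1cc(OC)cc(OCOC)c1
F2 | step 2 | 4-methoxy-2,6-bis(methoxymethoxy)benzaldehyde | COCOc1cc(OC)cc(OCOC)c1C=O
F3 | step 2 | racemic 3-[4-(benzyloxy)phenyl]-1-[4-methoxy-2,6-bis(methoxymethoxy)phenyl]prop-2-yn-1-ol | COCOc1cc(OC)cc(OCOC)c1C(O)C#Cc1ccc(OCc2ccccc2)cc1
F4 | step 2 | 3-[4-(benzyloxy)phenyl]-1-[4-methoxy-2,6-bis(methoxymethoxy)phenyl]prop-2-yn-1-one | COCOc1cc(OC)cc(OCOC)c1C(=O)C#Cc1ccc(OCc2ccccc2)cc1
F5 | step 1 | 1-methoxy-3,5-bis(methoxymethoxy)benzene (same structure as F1) | COCOc1cc(OC)cc(OCOC)c1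
F6 | step 1 | 2-iodo-5-methoxy-1,3-bis(methoxymethoxy)benzene | COCOc1cc(OC)cc(OCOC)c1I
F7 | step 4 | 5-(benzyloxy)-2-[4-(benzyloxy)phenyl]-2,3-epoxy-7-methoxychroman-4-one (racemic, one enantiomer drawn) | COc1cc(OCc2ccccc2)c2C(=O)[C@H]3O[C@]3(Oc2c1)c1ccc(OCc2ccccc2)cc1
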